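The numbers in the tables are calculated with made-up constants; scatter was added.

At 30.0 min the north-west flask reads 18.7 % of its charge as target and the west flask 53.1 %, although the north-west charge is 15.8 times the west charge.

| flask | substrate | remark | time |
|---|---|---|---|
| west | 0.048 M | run made earlier |  |
| north-west | 0.76 M | run made earlier |  |
| Saturday's | 0.040 M |  | 40 min |
| Thursday's | 0.60 M |  | 40 min |
| Wednesday's | 0.40 M |  | 40 min |
| Monday's | 0.20 M |  | 40 min |
| Sunday's | 0.14 M |  | 40 min |

| west: time / min | west: target / % | north-west: time / min | north-west: target / % |
|---|---|---|---|
| 2.50 | 0.2 | 2.50 | 2.7 |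
| 8.00 | 10.9 | 4.00 | 3.5 |
| 12.0 | 20.7 | 8.00 | 6.8 |
| 20.0 | 36.2 | 15.0 | 10.3 |
| 30.0 | 53.1 | 30.0 | 18.7 |

(scatter of a reading: 1 percentage point)

* all flasks from highest to lowest amount of target, in percent of the substrate charged, at 40 min (Saturday's / Thursday's / Wednesday's / Monday's / Sunday's)
* the amount of target, in percent of the substrate charged of the flask you put first, at 40 min
* the amount of target, in percent of the substrate charged of the flask you put last, at 40 min



My reckoning supposes that substrate leaves by a first-order route towards target and by a loss in the square of its concentration. A flask charged at x balance charges then ends with the share ln(1+x)/x as target, its ceiling (the overall selectivity for target). Reading the north-west value as that ceiling, with the west charge as trial inside the logarithm, gives the charge at which both routes draw equally at the start, the balance charge 0.0503 M.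

The west ceiling is then 70.2 %. The west readings stand short of it by 48.5 % of that ceiling at 20.0 min and 24.4 % at 30.0 min, so the gap shrinks to about half in 10.0 min. That leaves a reckoned gap of 12.3 % at 40 min. The reckoned ceiling of Saturday's is 73.6 % and that of Thursday's 21.5 %, so with the west gap carried over the reckoning puts Saturday's at 64.5 %.

The weak link is a gap taken from two scattered readings. Taken from 12.0 min to 30.0 min, it closes at 0.0590 /min, which leaves 13.5 %. With this gap carried over unchanged and a ceiling that falls as x rises, the reckoned order runs upward in charge, from Saturday's at 63.6 % to Thursday's at 18.6 %.

The forecast gives Saturday's > Sunday's > Monday's > Wednesday's > Thursday's, with 72 % (from 64 % to 80 %) and 26 % (from 22 % to 30 %), and says: “Lower charges therefore give the higher percentage.” Both its numbers stand above this reckoning.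

The flasks give Saturday's > Sunday's > Monday's > Wednesday's > Thursday's, with 63.0 % and 20.3 %.

    substrate → intermediate (k = 0.00100 /s)
    intermediate → target (k = 0.00180 /s)
    2 substrate → self-condensation product (k = 0.00940 /M/s)

Thursday's stands at 11.9 balance charges, with a reckoned ceiling of 21.5 %, and it holds 22.2 % of target at 400 min. Thursday's is low at 40 min because of the loss to self-condensation product: with that step taken away, Thursday's holds 81.3 % of target at that time instead of 20.3 %.

For Saturday's read at 25 min the reckoning gives a gap of 32.8 %, so its ceiling gives 49.5 % of target. That flask holds 47.2 % of target.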